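## The problem

The target is a 3,6''-linked biflavone. A genkwanin unit (5-hydroxy-7-methoxy-2-(4-hydroxyphenyl)chromen-4-one) is bonded through its pyranone carbon C3 to C6'' of a luteolin unit. The C3–C6'' bond is a biaryl-type axis with four ortho substituents (C4=O and the C2 aryl group on one side, the C5'' and C7'' hydroxyls on the other), so any late coupling at this bond is sterically costly. C6'' and C8'' of a 5,7-dioxygenated flavone are electronically almost equal, and a 2-substituted phloroglucinol can close its pyranone ring on either flanking oxygen, so 6''- against 8''-connectivity must be decided in a way that cannot leak. Of the seven oxygens only O7 is methylated, so the six others need protection that comes off without touching an unchelated aryl methyl ether. There is no stereocentre. The polyphenol is air-sensitive when free, flavone rings open in hot hydroxide or alkoxide, and strong protic acid can equilibrate 6''- and 8''-linked isomers (Wessely–Moser rearrangement).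

The feature that makes the key step possible is ring A of the luteolin unit (C4a''–C5''–C6''–C7''–C8''–C8a''). It is a phloroglucinol ring, that is, the enol form of a cyclic 1,3,5-tricarbonyl chain: C5'' and C7'' are at the acyl oxidation level and C6'', the very atom bonded to C3, is the methylene carbon between them. C8a'' carries the pyranone oxygen O1''. The ring can therefore be closed by two Claisen-type bonds (C7''–C8'' and C5''–C6'') between a C3–CH2–CO2Et side chain and a preformed 4-pyranone bearing a methyl group (future C8'') and an ester (future C5'') on adjacent carbons.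

## Retrosynthesis

**14 to 13.** The last operation only unmasks phenols. Precursor 13 carries benzyl ethers on O4', O3''' and O4''' and a methyl ether on the chelated O5, while O5'' and O7'' are free. The forward step must cleave benzyl ethers and the peri-methoxy group but not the 7-methoxy group; BCl3 does this through chelation to the C4 carbonyl.

**13 to 5 and 11 (key disconnection).** Ring A of the luteolin unit is opened at C7''–C8'' and C5''–C6''. This gives flavone-3-acetate 5 (its CH2 is C6'', its ester carbon C7'') and 4-pyranone ester 11 (its methyl carbon is C8'', its ester carbon C5''), joined in the flask through keto ester 12.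

- Against the neighbouring cut of the C3–C6'' bond, it avoids a tetra-ortho-substituted coupling: the crowded bond already exists in 5 as an unhindered sp2–sp3 bond.
- Against building the luteolin pyranone last on a 2-arylphloroglucinol, the 6''/8'' question never arises, because O1'' is already attached to the future C8a''.
- The precursors are two monocyclic or bicyclic pieces of about half the size each, and the product is the complete biflavone skeleton.
- The forward reaction must acylate the lateral anion of 11 at carbon, then close the ring through carbon and not oxygen, without opening either pyranone.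

**5 to 4.** The C3–CH2 bond is cut to 3-iodoflavone 4 and a zinc ester enolate. A two-carbon sp3 nucleophile is the smallest possible partner for the hindered C3 position. The forward step is a Negishi coupling of a Reformatsky reagent.

**4 to 3, then 1 and 2.** The iodinated pyranone ring comes from ynone 3 by electrophilic iodocyclisation. This makes the ring and the C3–I bond together, with no regiochemical question because the two ortho-methoxy groups of 3 are equivalent. Ynone 3 comes from acid chloride 1 and alkyne 2 by acyl Sonogashira coupling.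

**11 to 9 and 10, then 8, then 6 and 7.** The pyranone is cut at O1–C2 and C3–C4 into aroylketene 10 and enamino ester 9. The ketene carbon becomes C4, and the enamine α-carbon brings the ester to C3 next to the methyl-bearing C2, which is the arrangement the key step needs. Ketene 10 is released thermally from acyl Meldrum's acid 8, made from acid 6 and Meldrum's acid 7.

## Roads not taken

**Alternative 1:** (the obvious route) Cut C3–C6'' and join two complete flavones by Suzuki–Miyaura coupling of iodide 4 with {5,7-bis(benzyloxy)-2-[3,4-bis(benzyloxy)phenyl]-4-oxo-4H-chromen-6-yl}boronic acid A1. The bond formed has four ortho substituents. The boron partner is a 2,6-dioxygenated arylboronic acid, a class prone to protodeboronation, and oxidative addition occurs at an α-iodoenone flanked by an aryl group. A1 also needs about four steps from luteolin, and its 6-regiochemistry rests on a directing effect. The chosen plan forms the crowded bond as an sp2–sp3 bond, fixes C6'' by construction, and is one step shorter overall. This route is kept as the fallback for the key step.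

**Alternative 2:** Treat the genkwanin unit as a 2-aryl-isoflavone. Deoxybenzoin 1-(2-hydroxy-4,6-dimethoxyphenyl)-2-[2,4,6-tris(benzyloxy)phenyl]ethan-1-one A2 would be aroylated and cyclised to 2-[4-(benzyloxy)phenyl]-5,7-dimethoxy-3-[2,4,6-tris(benzyloxy)phenyl]-4H-chromen-4-one A3. The luteolin pyranone would then be built on the phloroglucinol ring by acylation, Baker–Venkataraman rearrangement and cyclodehydration. The hindered bond is made early and easily, but the route is linear (about ten steps). More seriously, the 2-arylphloroglucinol is symmetric, so the final ring closure can use either hydroxyl next to the acyl group and would also give the 8''-linked isomer 3-[2-(3,4-dihydroxyphenyl)-5,7-dihydroxy-4-oxo-4H-chromen-8-yl]-5-hydroxy-2-(4-hydroxyphenyl)-7-methoxy-4H-chromen-4-one A4. The chosen plan has no such branch point.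

**Alternative 3:** Cut C3–C6'' without prefunctionalisation: dehydrogenative coupling of 2-[4-(benzyloxy)phenyl]-5,7-dimethoxy-4H-chromen-4-one A5 with 2-[3,4-bis(benzyloxy)phenyl]-5,7-dihydroxy-4H-chromen-4-one A6. The forward step would be electrophilic palladation at C3 of A5 (Pd(OAc)2, silver oxidant) followed by C–H metalation of ring A of A6. It is the shortest route on paper. However, A6 offers two nearly equivalent C–H sites and the less hindered C8'' should win. Electrophilic palladation at flavone C3 is established only for coupling with alkenes. Reductive elimination would have to form a tetra-ortho-substituted axis in competition with homocoupling. Nothing in either substrate secures the selectivity that the chosen ring construction gets for free.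

Key step: step 6

Assumption: the C3–C6'' axis is drawn without configuration, so the target is taken as the configurationally undefined compound and no atroposelection is attempted.

## Route

**Step 1**
Reactants: 1 2,4,6-trimethoxybenzoyl chloride; 2 1-(benzyloxy)-4-ethynylbenzene
Product: 3 3-[4-(benzyloxy)phenyl]-1-(2,4,6-trimethoxyphenyl)prop-2-yn-1-one
Conditions: PdCl2(PPh3)2 (2 mol %), CuI (4 mol %), Et3N (1.5 equiv), THF, 25 °C
Reagents that add atoms: none
Why: Acyl Sonogashira coupling of an acid chloride with a terminal alkyne; the neutral room-temperature conditions leave the benzyl and methyl ethers untouched.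

**Step 2**
Reactants: 3 3-[4-(benzyloxy)phenyl]-1-(2,4,6-trimethoxyphenyl)prop-2-yn-1-one
Product: 4 2-[4-(benzyloxy)phenyl]-3-iodo-5,7-dimethoxy-4H-chromen-4-one
Conditions: ICl (1.5 equiv), CH2Cl2, −78 → 25 °C; aq. Na2S2O3
Reagents that add atoms: iodine monochloride, ClI
Why: Electrophilic iodocyclisation: iodonium activation of the alkyne, 6-endo-dig attack of an ortho-methoxy oxygen on the aryl-bearing alkyne carbon, and SN2 demethylation of the oxonium ion by chloride. The two ortho-methoxy groups are equivalent, so a single chromone with iodine at C3 should form.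

**Step 3**
Reactants: 4 2-[4-(benzyloxy)phenyl]-3-iodo-5,7-dimethoxy-4H-chromen-4-one
Product: 5 ethyl 2-{2-[4-(benzyloxy)phenyl]-5,7-dimethoxy-4-oxo-4H-chromen-3-yl}acetate
Conditions: BrZnCH2CO2Et (2 equiv), Pd(dba)2 (5 mol %), XPhos (10 mol %), THF, 60 °C
Reagents that add atoms: bromo(2-ethoxy-2-oxoethyl)zinc, CCOC(=O)C[Zn]Br
Why: Negishi coupling of a Reformatsky reagent (palladium-catalysed α-arylation of a zinc ester enolate) at the C3–I bond. The small sp3 nucleophile should tolerate the two flanking substituents, and it installs the carbon that becomes C6''.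

**Step 4**
Reactants: 6 3,4-bis(benzyloxy)benzoic acid; 7 2,2-dimethyl-1,3-dioxane-4,6-dione (Meldrum's acid)
Product: 8 5-{[3,4-bis(benzyloxy)phenyl](hydroxy)methylidene}-2,2-dimethyl-1,3-dioxane-4,6-dione
Conditions: DCC (1.1 equiv), DMAP (1.5 equiv), CH2Cl2, 0 → 25 °C
Reagents that add atoms: none
Why: Carbodiimide-mediated C-acylation of Meldrum's acid; the product is a chelated enol and a storable precursor of the aroylketene.

**Step 5**
Reactants: 8 5-{[3,4-bis(benzyloxy)phenyl](hydroxy)methylidene}-2,2-dimethyl-1,3-dioxane-4,6-dione; 9 ethyl (2E)-3-(pyrrolidin-1-yl)but-2-enoate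
Product: 11 ethyl 6-[3,4-bis(benzyloxy)phenyl]-2-methyl-4-oxo-4H-pyran-3-carboxylate, via aroylketene 10 (not isolated)
Conditions: 8 (1.5 equiv), 9 (1.0 equiv), toluene, 100 °C; dilute aq. HCl wash
Reagents that add atoms: none
Why: Thermal fragmentation of 8 (loss of acetone and CO2) releases aroylketene 10, which acylates the nucleophilic α-carbon of enamine 9; oxa-cyclisation onto the iminium carbon and loss of pyrrolidine give the 4-pyranone (the enamine variant of the acylketene γ-pyrone synthesis). The ester necessarily ends on C3 next to the methyl-bearing C2.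

**Step 6**
Reactants: 5 ethyl 2-{2-[4-(benzyloxy)phenyl]-5,7-dimethoxy-4-oxo-4H-chromen-3-yl}acetate; 11 ethyl 6-[3,4-bis(benzyloxy)phenyl]-2-methyl-4-oxo-4H-pyran-3-carboxylate
Product: 13 2-[4-(benzyloxy)phenyl]-3-{2-[3,4-bis(benzyloxy)phenyl]-5,7-dihydroxy-4-oxo-4H-chromen-6-yl}-5,7-dimethoxy-4H-chromen-4-one, via keto ester 12 (not isolated)
Conditions: 11 (2.0 equiv), LiN(SiMe3)2 (2.0 equiv), THF, −78 °C; 5 (1.0 equiv), −78 → 0 °C; then LiN(SiMe3)2 (3.0 equiv), 0 → 45 °C; aq. HCl
Reagents that add atoms: none
Why: Proposed new method: LiN(SiMe3)2 deprotonates the 2-methyl group of 11, which is vinylogous to both the ring ketone and the ester; the α-carbon of this dienolate (C3) is quaternary, so only the γ-carbon can be acylated, and Claisen condensation with the unhindered ester of 5 gives keto ester 12 as its enolate (bond C7''–C8''). The second portion of base forms the dianion of 12, whose less stabilised carbanion (the CH between the new ketone and flavone C3) attacks the pyranone ester in a 6-exo-trig Dieckmann closure (bond C5''–C6''); loss of ethoxide and double enolisation aromatise the ring to the 5'',7''-diol. The closest known reaction types are the Staunton–Weinreb annulation of ortho-toluate anions and the base-induced Claisen cyclisation of 2-(2-oxoalkyl)benzoates and β-polyketo esters to naphthalene-1,3-diols and acylphloroglucinols; new here is the 2-methyl-4-pyranone-3-carboxylate as toluate surrogate, so that the ring formed is ring A of a flavone. No stereocentre is created. The 6''- rather than 8''-connectivity is fixed by the substrate: O1'' is already bonded to the carbon that becomes C8a'', the methyl carbon becomes C8'', and the flavone-bearing carbon can only end between the two new hydroxyls. The closure must go through carbon and not oxygen; O-closure to a fused 2-pyranone is reversible in the presence of ethoxide, whereas C-closure ends in an aromatic bis-phenoxide and drains the equilibrium. The aprotic, non-nucleophilic base keeps both pyranone rings closed, so no ring-opened triketone that could reclose towards C8'' should form.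

**Step 7**
Reactants: 13 2-[4-(benzyloxy)phenyl]-3-{2-[3,4-bis(benzyloxy)phenyl]-5,7-dihydroxy-4-oxo-4H-chromen-6-yl}-5,7-dimethoxy-4H-chromen-4-one
Product: 14 3-[2-(3,4-dihydroxyphenyl)-5,7-dihydroxy-4-oxo-4H-chromen-6-yl]-5-hydroxy-2-(4-hydroxyphenyl)-7-methoxy-4H-chromen-4-one
Conditions: BCl3 (12 equiv), C6HMe5 (9 equiv), CH2Cl2, −78 → 0 °C; then H2O
Reagents that add atoms: none
Why: Lewis-acid debenzylation with pentamethylbenzene as cation scavenger, followed on warming by chelation-controlled demethylation of the methoxy group peri to the C4 carbonyl. The unchelated 7-methoxy group should survive, since BCl3 cleaves ordinary aryl methyl ethers only slowly at this temperature.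

## Compound list

1 | 2,4,6-trimethoxybenzoyl chloride | COc1cc(OC)c(C(=O)Cl)c(OC)c1 | starting material
2 | 1-(benzyloxy)-4-ethynylbenzene | C#Cc1ccc(OCc2ccccc2)cc1 | starting material
3 | 3-[4-(benzyloxy)phenyl]-1-(2,4,6-trimethoxyphenyl)prop-2-yn-1-one | COc1cc(OC)c(C(=O)C#Cc2ccc(OCc3ccccc3)cc2)c(OC)c1 | intermediate
4 | 2-[4-(benzyloxy)phenyl]-3-iodo-5,7-dimethoxy-4H-chromen-4-one | COc1cc(OC)c2c(=O)c(I)c(-c3ccc(OCc4ccccc4)cc3)oc2c1 | intermediate
5 | ethyl 2-{2-[4-(benzyloxy)phenyl]-5,7-dimethoxy-4-oxo-4H-chromen-3-yl}acetate | CCOC(=O)Cc1c(-c2ccc(OCc3ccccc3)cc2)oc2cc(OC)cc(OC)c2c1=O | intermediate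
6 | 3,4-bis(benzyloxy)benzoic acid | OC(=O)c1ccc(OCc2ccccc2)c(OCc2ccccc2)c1 | starting material
7 | 2,2-dimethyl-1,3-dioxane-4,6-dione (Meldrum's acid) | CC1(C)OC(=O)CC(=O)O1 | starting material
8 | 5-{[3,4-bis(benzyloxy)phenyl](hydroxy)methylidene}-2,2-dimethyl-1,3-dioxane-4,6-dione | CC1(C)OC(=O)C(=C(O)c2ccc(OCc3ccccc3)c(OCc3ccccc3)c2)C(=O)O1 | intermediate
9 | ethyl (2E)-3-(pyrrolidin-1-yl)but-2-enoate | CCOC(=O)/C=C(\C)N1CCCC1 | starting material
10 | 3-[3,4-bis(benzyloxy)phenyl]-3-oxoprop-1-en-1-one (aroylketene) | O=C=CC(=O)c1ccc(OCc2ccccc2)c(OCc2ccccc2)c1 | intermediate (not isolated)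
11 | ethyl 6-[3,4-bis(benzyloxy)phenyl]-2-methyl-4-oxo-4H-pyran-3-carboxylate | CCOC(=O)c1c(C)oc(-c2ccc(OCc3ccccc3)c(OCc3ccccc3)c2)cc1=O | intermediate
12 | ethyl 6-[3,4-bis(benzyloxy)phenyl]-2-(3-{2-[4-(benzyloxy)phenyl]-5,7-dimethoxy-4-oxo-4H-chromen-3-yl}-2-oxopropyl)-4-oxo-4H-pyran-3-carboxylate | CCOC(=O)c1c(CC(=O)Cc2c(-c3ccc(OCc4ccccc4)cc3)oc3cc(OC)cc(OC)c3c2=O)oc(-c2ccc(OCc3ccccc3)c(OCc3ccccc3)c2)cc1=O | intermediate (not isolated)
13 | 2-[4-(benzyloxy)phenyl]-3-{2-[3,4-bis(benzyloxy)phenyl]-5,7-dihydroxy-4-oxo-4H-chromen-6-yl}-5,7-dimethoxy-4H-chromen-4-one | COc1cc(OC)c2c(=O)c(-c3c(O)cc4oc(-c5ccc(OCc6ccccc6)c(OCc6ccccc6)c5)cc(=O)c4c3O)c(-c3ccc(OCc4ccccc4)cc3)oc2c1 | intermediate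
14 | 3-[2-(3,4-dihydroxyphenyl)-5,7-dihydroxy-4-oxo-4H-chromen-6-yl]-5-hydroxy-2-(4-hydroxyphenyl)-7-methoxy-4H-chromen-4-one | COc1cc(O)c2c(=O)c(-c3c(O)cc4oc(-c5ccc(O)c(O)c5)cc(=O)c4c3O)c(-c3ccc(O)cc3)oc2c1 | target

## Step count and least certain steps

Total step count: 7. Longest linear sequence: 5 steps (steps 1, 2, 3, 6, 7).

**Step 6 (key step, proposed new method).**
- *What may go wrong:* The Claisen acylation may stall, because the stabilised dienolate of 11 is a modest nucleophile and proton transfer from the acidic product 12 consumes it. The enolate oxygen of 12 may close on the pyranone ester (lactonisation to a fused 2-pyranone) faster than the carbon closure. Prolonged warming with ethoxide may open a pyranone ring and blur the regiochemistry.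
- *Fallback (known chemistry):* It sets out from 4 and comes back at 14.
  - Commercial luteolin would be benzylated at O7, O3' and O4' (BnBr, K2CO3, DMF; the chelated 5-hydroxyl stays free) to give 7-(benzyloxy)-2-[3,4-bis(benzyloxy)phenyl]-5-hydroxy-4H-chromen-4-one F1.
  - Iodination ortho to the free 5-hydroxyl (benzyltrimethylammonium dichloroiodate, CaCO3, CH2Cl2/MeOH) should give 7-(benzyloxy)-2-[3,4-bis(benzyloxy)phenyl]-5-hydroxy-6-iodo-4H-chromen-4-one F2.
  - O-benzylation (BnBr, K2CO3, DMF, 70 °C) gives 5,7-bis(benzyloxy)-2-[3,4-bis(benzyloxy)phenyl]-6-iodo-4H-chromen-4-one F3.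
  - Miyaura borylation (B2pin2, PdCl2(dppf), KOAc, dioxane, 90 °C) gives 5,7-bis(benzyloxy)-2-[3,4-bis(benzyloxy)phenyl]-6-(4,4,5,5-tetramethyl-1,3,2-dioxaborolan-2-yl)-4H-chromen-4-one F4.
  - Suzuki–Miyaura coupling of F4 with 4 (Pd(OAc)2, SPhos, K3PO4, toluene/H2O, 100 °C) gives 2-[4-(benzyloxy)phenyl]-3-{5,7-bis(benzyloxy)-2-[3,4-bis(benzyloxy)phenyl]-4-oxo-4H-chromen-6-yl}-5,7-dimethoxy-4H-chromen-4-one F5.
  - Under the conditions of step 7, F5 loses five benzyl groups and the peri-methyl group to give 14.

**Step 5.**
- *What may go wrong:* The ketene may be intercepted by the pyrrolidine that the reaction itself liberates, or may dimerise, before the weakly nucleophilic push–pull enamine reacts.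
- *Fallback:* It sets out from 6 and comes back at 11. Esterification (MeOH, cat. H2SO4) gives methyl 3,4-bis(benzyloxy)benzoate F6. The terminal-methyl dianion of commercial ethyl 2-acetyl-3-oxobutanoate (NaH, then LiN(iPr)2, THF, 0 °C) is aroylated by F6 (acylation of a β-diketone dianion by an aromatic ester) to give ethyl 2-acetyl-5-[3,4-bis(benzyloxy)phenyl]-3,5-dioxopentanoate F7. Acid-catalysed cyclodehydration between the two outer ketone groups (p-TsOH, toluene, reflux with water removal) gives 11.

**Step 3.**
- *What may go wrong:* Transmetalation at the hindered α-iodoenone may be slow, so that protodeiodination or attack of the zinc enolate on the chromone ring competes.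
- *Fallback:* It sets out from 4 and comes back at 5. Sonogashira coupling with ethoxyethyne (PdCl2(PPh3)2, CuI, Et3N, THF, 25 °C) gives 2-[4-(benzyloxy)phenyl]-3-(ethoxyethynyl)-5,7-dimethoxy-4H-chromen-4-one F8. Acid-catalysed hydration of the ynol ether (cat. p-TsOH, wet EtOH, 25 °C) gives ester 5 directly.

**Step 7.**
- *What may go wrong:* Benzyl cations may be captured by the very electron-rich ring A of the luteolin unit (C-benzylation at C8'') in competition with the scavenger. The chelated 5-methoxy group may be cleaved incompletely at a temperature where the 7-methoxy group is still safe.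
- *Fallback:* It sets out from 13 and comes back at 14. Hydrogenolysis (H2, Pd/C, THF/MeOH, 25 °C), which generates no carbocations, gives 3-[2-(3,4-dihydroxyphenyl)-5,7-dihydroxy-4-oxo-4H-chromen-6-yl]-2-(4-hydroxyphenyl)-5,7-dimethoxy-4H-chromen-4-one F9. Chelation-controlled peri-demethylation (AlCl3, MeCN, 50 °C) then gives 14.

## Further compounds

F1 | step 6 | 7-(benzyloxy)-2-[3,4-bis(benzyloxy)phenyl]-5-hydroxy-4H-chromen-4-one | O=c1cc(-c2ccc(OCc3ccccc3)c(OCc3ccccc3)c2)oc2cc(OCc3ccccc3)cc(O)c12
F2 | step 6 | 7-(benzyloxy)-2-[3,4-bis(benzyloxy)phenyl]-5-hydroxy-6-iodo-4H-chromen-4-one | O=c1cc(-c2ccc(OCc3ccccc3)c(OCc3ccccc3)c2)oc2cc(OCc3ccccc3)c(I)c(O)c12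
F3 | step 6 | 5,7-bis(benzyloxy)-2-[3,4-bis(benzyloxy)phenyl]-6-iodo-4H-chromen-4-one | O=c1cc(-c2ccc(OCc3ccccc3)c(OCc3ccccc3)c2)oc2cc(OCc3ccccc3)c(I)c(OCc3ccccc3)c12
F4 | step 6 | 5,7-bis(benzyloxy)-2-[3,4-bis(benzyloxy)phenyl]-6-(4,4,5,5-tetramethyl-1,3,2-dioxaborolan-2-yl)-4H-chromen-4-one | O=c1cc(-c2ccc(OCc3ccccc3)c(OCc3ccccc3)c2)oc2cc(OCc3ccccc3)c(B3OC(C)(C)C(C)(C)O3)c(OCc3ccccc3)c12
F5 | step 6 | 2-[4-(benzyloxy)phenyl]-3-{5,7-bis(benzyloxy)-2-[3,4-bis(benzyloxy)phenyl]-4-oxo-4H-chromen-6-yl}-5,7-dimethoxy-4H-chromen-4-one | COc1cc(OC)c2c(=O)c(-c3c(OCc4ccccc4)cc4oc(-c5ccc(OCc6ccccc6)c(OCc6ccccc6)c5)cc(=O)c4c3OCc3ccccc3)c(-c3ccc(OCc4ccccc4)cc3)oc2c1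
F6 | step 5 | methyl 3,4-bis(benzyloxy)benzoate | COC(=O)c1ccc(OCc2ccccc2)c(OCc2ccccc2)c1
F7 | step 5 | ethyl 2-acetyl-5-[3,4-bis(benzyloxy)phenyl]-3,5-dioxopentanoate | CCOC(=O)C(C(C)=O)C(=O)CC(=O)c1ccc(OCc2ccccc2)c(OCc2ccccc2)c1
F8 | step 3 | 2-[4-(benzyloxy)phenyl]-3-(ethoxyethynyl)-5,7-dimethoxy-4H-chromen-4-one | CCOC#Cc1c(-c2ccc(OCc3ccccc3)cc2)oc2cc(OC)cc(OC)c2c1=O
F9 | step 7 | 3-[2-(3,4-dihydroxyphenyl)-5,7-dihydroxy-4-oxo-4H-chromen-6-yl]-2-(4-hydroxyphenyl)-5,7-dimethoxy-4H-chromen-4-one | COc1cc(OC)c2c(=O)c(-c3c(O)cc4oc(-c5ccc(O)c(O)c5)cc(=O)c4c3O)c(-c3ccc(O)cc3)oc2c1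
A1 | alternative 1 | {5,7-bis(benzyloxy)-2-[3,4-bis(benzyloxy)phenyl]-4-oxo-4H-chromen-6-yl}boronic acid | O=c1cc(-c2ccc(OCc3ccccc3)c(OCc3ccccc3)c2)oc2cc(OCc3ccccc3)c(B(O)O)c(OCc3ccccc3)c12
A2 | alternative 2 | 1-(2-hydroxy-4,6-dimethoxyphenyl)-2-[2,4,6-tris(benzyloxy)phenyl]ethan-1-one | COc1cc(O)c(C(=O)Cc2c(OCc3ccccc3)cc(OCc3ccccc3)cc2OCc2ccccc2)c(OC)c1
A3 | alternative 2 | 2-[4-(benzyloxy)phenyl]-5,7-dimethoxy-3-[2,4,6-tris(benzyloxy)phenyl]-4H-chromen-4-one | COc1cc(OC)c2c(=O)c(-c3c(OCc4ccccc4)cc(OCc4ccccc4)cc3OCc3ccccc3)c(-c3ccc(OCc4ccccc4)cc3)oc2c1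
A4 | alternative 2 | 3-[2-(3,4-dihydroxyphenyl)-5,7-dihydroxy-4-oxo-4H-chromen-8-yl]-5-hydroxy-2-(4-hydroxyphenyl)-7-methoxy-4H-chromen-4-one | COc1cc(O)c2c(=O)c(-c3c(O)cc(O)c4c(=O)cc(-c5ccc(O)c(O)c5)oc34)c(-c3ccc(O)cc3)oc2c1
A5 | alternative 3 | 2-[4-(benzyloxy)phenyl]-5,7-dimethoxy-4H-chromen-4-one | COc1cc(OC)c2c(=O)cc(-c3ccc(OCc4ccccc4)cc3)oc2c1
A6 | alternative 3 | 2-[3,4-bis(benzyloxy)phenyl]-5,7-dihydroxy-4H-chromen-4-one | O=c1cc(-c2ccc(OCc3ccccc3)c(OCc3ccccc3)c2)oc2cc(O)cc(O)c12
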